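## Retrosynthetic overview

1. Labels: C1 is the ring CH carrying the side chain, C2/C3 the ring CH2 groups and C4 the ring CHCH3. C4a/C8a are the fusion carbons next to C4/C1. C5 and C6 are C–OH, C7 is C–CO2H and C8 is the aromatic CH. In the chain, C11 is the CH bearing C18H2OAc, C12–C14 are CH2, C15 is CHCH3 and C16 is its CH2OAc.
2. Feature: the saturated ring C1–C2–C3–C4–C4a–C8a, with its trans C1/C4 pair, is the p-menthane ring of (R)-carvone (carvone C5 = C1, C2 = C4, C1 = C4a, C6 = C8a). The arene edge C5(O)–C6(O)–C7(CO2H) is a 4-oxygenated acetoacetate, so only C8 has to be added.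
3. Late disconnections: (a) hydrogenolysis of one benzyl ether and one benzyl ester. (b) C7–C8 and C4a–C5, which opens the arene to a β-chloro enal (CHO = C8 on C8a, Cl on C4a) and benzyl 4-(benzyloxy)-3-oxobutanoate. (c) C8–C8a and C4a–Cl, by chloroformylation of the 2,5-trans ketone.
4. Early disconnections: (d) C11–H and C18–O, by catalyst-controlled hydroboration of the C11=C18 methylidene. (e) C12–C13, by copper-catalysed coupling of the ketal of 10-chlorodihydrocarvone with a C13–C16 Grignard reagent made from (R)-3-bromo-2-methylpropan-1-ol.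
5. Ring order: the cyclohexane ring comes from carvone. The benzene ring is the only ring made, and it is closed in step 13.

Key step: step 13

Assumption: (R)-DTBM-SEGPHOS is taken to deliver hydride to the C11 face that leads to the 11S alcohol. This sense must be confirmed by correlation on the first run, and the (S)-ligand replaces it without further change if the sense is opposite.

## Route

Step 1
Reactants: 1 (R)-carvone
Product: 3 (2R,5R)-2-methyl-5-(prop-1-en-2-yl)cyclohexan-1-one (trans-dihydrocarvone), via lithium enolate 2 (not isolated)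
Conditions: Li, NH3(l), t-BuOH (1 equiv), THF, −78 °C; then NH4Cl(s); chromatography
Reagents that add atoms: none
Why: Birch-type dissolving-metal conjugate reduction touches only the enone, and enolate 2 is protonated axially at C4 on the half-chair that keeps the isopropenyl group equatorial, which should give the diequatorial trans ketone (also the thermodynamic epimer), with any cis epimer removed by chromatography.

Step 2
Reactants: 3 trans-dihydrocarvone
Product: 4 (2R,5R)-5-(3-chloroprop-1-en-2-yl)-2-methylcyclohexan-1-one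
Conditions: Ca(OCl)2, CO2(s), CH2Cl2/H2O, 0 °C
Reagents that add atoms: calcium hypochlorite [Ca+2].[O-]Cl.[O-]Cl
Why: Ene-type allylic chlorination by HOCl made in the flask attacks only the electron-rich 1,1-disubstituted alkene and loses a methyl proton, as it does with carvone, so the methyl group becomes C12H2Cl and no stereocentre is touched.

Step 3
Reactants: 4 chloro ketone
Product: 5 (6R,9R)-9-(3-chloroprop-1-en-2-yl)-6-methyl-1,4-dioxaspiro[4.5]decane
Conditions: (TMSOCH2)2, TMSOTf (cat.), CH2Cl2, −78 to −20 °C; pyridine quench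
Reagents that add atoms: 1,2-bis(trimethylsilyloxy)ethane C[Si](C)(C)OCCO[Si](C)(C)C
Why: Noyori ketalisation under cold aprotic conditions masks the ketone against the Grignard and copper hydride steps without solvolysing the allylic chloride or equilibrating C4.

Step 4
Reactants: 6 (R)-3-bromo-2-methylpropan-1-ol
Product: 7 [(2R)-3-bromo-2-methylpropoxy](tert-butyl)dimethylsilane
Conditions: TBSCl, imidazole, CH2Cl2, 0 °C to rt
Reagents that add atoms: tert-butyldimethylsilyl chloride CC(C)(C)[Si](C)(C)Cl
Why: Standard silylation of a primary alcohol gives a Grignard-stable ether on the future C16 oxygen, and C15 is bought in with the configuration required.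

Step 5
Reactants: 7 silyl ether bromide
Product: 9 (3S)-4-[(tert-butyldimethylsilyl)oxy]-3-methylbutan-1-ol, via Grignard reagent 8 (not isolated)
Conditions: Mg, THF, 40 °C; then (CH2O)n, 0 °C to rt; aq NH4Cl
Reagents that add atoms: formaldehyde (from paraformaldehyde) C=O
Why: Grignard formation and hydroxymethylation with formaldehyde add C13, and C15 is β to the carbanion and cannot invert (the descriptor changes only through priorities).

Step 6
Reactants: 9 homologated alcohol
Product: 10 [(2S)-4-bromo-2-methylbutoxy](tert-butyl)dimethylsilane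
Conditions: CBr4, PPh3, CH2Cl2, 0 °C
Reagents that add atoms: carbon tetrabromide BrC(Br)(Br)Br
Why: The Appel reaction converts the unhindered primary alcohol into the bromide under near-neutral conditions that a primary TBS ether tolerates.

Step 7
Reactants: 10 C13–C16 bromide; 5 allylic chloride ketal
Product: 12 tert-butyl({(2S)-2-methyl-6-[(6R,9R)-6-methyl-1,4-dioxaspiro[4.5]decan-9-yl]hept-6-en-1-yl}oxy)dimethylsilane, via Grignard reagent 11 (not isolated)
Conditions: Mg, THF, 40 °C; then 5, Li2CuCl4 (5 mol %), THF, −20 to 0 °C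
Reagents that add atoms: none
Why: Kochi-type copper-catalysed allyl–alkyl coupling forms C12–C13, and because both termini of the 2-substituted allyl unit are CH2 the SN2 and SN2' pathways give the same product.

Step 8
Reactants: 12 methylidene ketal
Product: 14 (2S,6S)-7-[(tert-butyldimethylsilyl)oxy]-6-methyl-2-[(6R,9R)-6-methyl-1,4-dioxaspiro[4.5]decan-9-yl]heptan-1-ol, via pinacol boronate 13 (not isolated)
Conditions: CuCl (5 mol %), (R)-DTBM-SEGPHOS (5.5 mol %), KOt-Bu (10 mol %), HBpin, THF, rt; then H2O2, NaOH, 0 °C to rt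
Reagents that add atoms: hydrogen peroxide OO (oxygen on C18); pinacolborane CC1(C)OBOC1(C)C (boron and pinacolate of 13 only)
Why: Copper hydride catalysed anti-Markovnikov asymmetric hydroboration of an aliphatic 1,1-disubstituted alkene sets C11 in the hydrocupration, where the ligand pocket tells the ring CH from the linear chain (related additions to isopropenylcyclohexanes are catalyst-controlled), and the C–B bond is then oxidised at the achiral C18.

Step 9
Reactants: 14 silyl ether ketal alcohol
Product: 15 (2R,5R)-5-[(2S,6S)-1,7-dihydroxy-6-methylheptan-2-yl]-2-methylcyclohexan-1-one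
Conditions: 2 M HCl, THF, rt
Reagents that add atoms: water O (ketone oxygen)
Why: Aqueous acid removes the dioxolane and the primary TBS ether in one operation, and C4, which can equilibrate here, rests in the diequatorial trans arrangement that is the thermodynamic one.

Step 10
Reactants: 15 keto diol
Product: 16 (2S,6S)-2-methyl-6-[(1R,4R)-4-methyl-3-oxocyclohexyl]heptane-1,7-diyl diacetate
Conditions: Ac2O, pyridine, DMAP (cat.), CH2Cl2, 0 °C to rt; chromatography
Reagents that add atoms: acetic anhydride CC(=O)OC(C)=O
Why: DMAP-catalysed acetylation installs both final acetates, which also shield the hydroxyl groups from the Vilsmeier reagent, and any cis C4 epimer is removed at this easily purified stage.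

Step 11
Reactants: 16 keto diacetate
Product: 18 (2S,6S)-6-[(1S,4R)-3-chloro-2-formyl-4-methylcyclohex-2-en-1-yl]-2-methylheptane-1,7-diyl diacetate, via chlorovinyl iminium salt 17 (not isolated)
Conditions: POCl3, DMF, ClCH2CH2Cl, 0 to 50 °C; then aq NaOAc, 0 °C
Reagents that add atoms: N,N-dimethylformamide CN(C)C=O (C8); phosphoryl chloride O=P(Cl)(Cl)Cl (chlorine on C4a); water O (formyl oxygen)
Why: In this Vilsmeier–Haack–Arnold chloroformylation only the enol toward C8a can go on to an enaminone and then to 17, so C8 lands on C8a and chlorine on C4a, the acetates are inert, and the trans C1/C4 relation is preferred both in 16 (diequatorial) and in 17 and 18 (both groups pseudoaxial, away from the iminium arm and the chlorine).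

Step 12
Reactants: 19 ethyl 4-(benzyloxy)-3-oxobutanoate
Product: 20 benzyl 4-(benzyloxy)-3-oxobutanoate
Conditions: BnOH, DMAP (cat.), toluene, reflux (EtOH distilled off)
Reagents that add atoms: benzyl alcohol OCc1ccccc1
Why: DMAP-catalysed transesterification of a β-keto ester (acylketene pathway) is selective for this ester type and makes both protecting groups of the C5–C7 unit hydrogenolysable.

Step 13
Reactants: 18 β-chloro enal; 20 benzyl 4-(benzyloxy)-3-oxobutanoate
Product: 23 benzyl (5R,8S)-4-(benzyloxy)-8-[(2S,6S)-1,7-diacetoxy-6-methylheptan-2-yl]-3-hydroxy-5-methyl-5,6,7,8-tetrahydronaphthalene-2-carboxylate, via Knoevenagel adduct 21 (not isolated), via chlorocyclohexadiene 22 (not isolated)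
Conditions: TiCl4 (2 equiv), pyridine (4 equiv), THF, 0 °C to rt; then Et3N (3 equiv), 50 °C; aq citric acid
Reagents that add atoms: none
Why: TiCl4/pyridine (Lehnert modification of the Knoevenagel condensation) binds the formyl oxygen and the 1,3-dicarbonyl unit, so the most acidic carbon of 20 (C7) adds to C8 and water is lost to give 21, whose E and Z forms interconvert, and Et3N then enolises the titanium-chelated α-benzyloxy ketone toward C5. The trienolate C5=C6–C7=C8–C8a=C4a closes the six-membered ring by disrotatory 6π electrocyclisation (equally a 6-endo vinylogous addition of C5 to C4a) to 22, and loss of HCl across C4a–C5 makes the benzene ring irreversibly. The closest known reaction type is the benzannulation of Vilsmeier-derived β-chlorovinyl aldehydes with acetoacetates and acetonedicarboxylates to benzoates and salicylates, of which this is an application to a 4-benzyloxy partner. No stereocentre is created, because the sp3 centres C4a and C5 of 22 disappear on aromatisation. The step needs regiocontrol (C7 to C8 and C5 to C4a, not the reverse), which is secured by Lewis-acid activation of the aldehyde, by the shielding of the fully substituted C4a and by the absence of a free enolate in the first stage; a secondary-amine salt is avoided because it would displace the vinylic chloride, could scramble C4 through a dienamine and could not absorb the equivalent of HCl. C1 and C4 should survive because C1–H is not conjugated to the acceptor and the C4 methyl group sits pseudoaxial to avoid the chlorine, leaving C4–H near the nodal plane of the π system.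

Step 14
Reactants: 23 benzyl ester benzyl ether
Product: 24 (5R,8S)-8-[(2S,6S)-1,7-diacetoxy-6-methylheptan-2-yl]-3,4-dihydroxy-5-methyl-5,6,7,8-tetrahydronaphthalene-2-carboxylic acid (target)
Conditions: H2 (1 atm), Pd/C (10 wt %), EtOAc/EtOH, rt
Reagents that add atoms: none
Why: Catalytic hydrogenolysis cleaves the aryl benzyl ether and the benzyl ester together and leaves the acetates, the arene and the benzylic C–H centres C1 and C4 unchanged.

## Compound list

1 | (R)-carvone | CC1=CC[C@H](CC1=O)C(C)=C | starting material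
2 | lithium (5R)-2-methyl-5-(prop-1-en-2-yl)cyclohex-1-en-1-olate (not isolated) | C=C(C)[C@@H]1CCC(C)=C([O-])C1.[Li+] | intermediate
3 | (2R,5R)-2-methyl-5-(prop-1-en-2-yl)cyclohexan-1-one | C=C(C)[C@@H]1CC[C@@H](C)C(=O)C1 | intermediate
4 | (2R,5R)-5-(3-chloroprop-1-en-2-yl)-2-methylcyclohexan-1-one | ClCC(=C)[C@@H]1CC[C@@H](C)C(=O)C1 | intermediate
5 | (6R,9R)-9-(3-chloroprop-1-en-2-yl)-6-methyl-1,4-dioxaspiro[4.5]decane | ClCC(=C)[C@@H]1CC[C@@H](C)C2(C1)OCCO2 | intermediate
6 | (R)-3-bromo-2-methylpropan-1-ol | OC[C@@H](C)CBr | starting material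
7 | [(2R)-3-bromo-2-methylpropoxy](tert-butyl)dimethylsilane | CC(C)(C)[Si](C)(C)OC[C@@H](C)CBr | intermediate
8 | {(2R)-3-[(tert-butyldimethylsilyl)oxy]-2-methylpropyl}magnesium bromide (not isolated) | CC(C)(C)[Si](C)(C)OC[C@@H](C)C[Mg]Br | intermediate
9 | (3S)-4-[(tert-butyldimethylsilyl)oxy]-3-methylbutan-1-ol | CC(C)(C)[Si](C)(C)OC[C@@H](C)CCO | intermediate
10 | [(2S)-4-bromo-2-methylbutoxy](tert-butyl)dimethylsilane | CC(C)(C)[Si](C)(C)OC[C@@H](C)CCBr | intermediate
11 | {(3S)-4-[(tert-butyldimethylsilyl)oxy]-3-methylbutyl}magnesium bromide (not isolated) | CC(C)(C)[Si](C)(C)OC[C@@H](C)CC[Mg]Br | intermediate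
12 | tert-butyl({(2S)-2-methyl-6-[(6R,9R)-6-methyl-1,4-dioxaspiro[4.5]decan-9-yl]hept-6-en-1-yl}oxy)dimethylsilane | CC(C)(C)[Si](C)(C)OC[C@@H](C)CCCC(=C)[C@@H]1CC[C@@H](C)C2(C1)OCCO2 | intermediate
13 | 2-{(2S,6S)-7-[(tert-butyldimethylsilyl)oxy]-6-methyl-2-[(6R,9R)-6-methyl-1,4-dioxaspiro[4.5]decan-9-yl]heptyl}-4,4,5,5-tetramethyl-1,3,2-dioxaborolane (not isolated) | CC(C)(C)[Si](C)(C)OC[C@@H](C)CCC[C@H](CB2OC(C)(C)C(C)(C)O2)[C@@H]1CC[C@@H](C)C3(C1)OCCO3 | intermediate
14 | (2S,6S)-7-[(tert-butyldimethylsilyl)oxy]-6-methyl-2-[(6R,9R)-6-methyl-1,4-dioxaspiro[4.5]decan-9-yl]heptan-1-ol | CC(C)(C)[Si](C)(C)OC[C@@H](C)CCC[C@H](CO)[C@@H]1CC[C@@H](C)C2(C1)OCCO2 | intermediate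
15 | (2R,5R)-5-[(2S,6S)-1,7-dihydroxy-6-methylheptan-2-yl]-2-methylcyclohexan-1-one | OC[C@@H](C)CCC[C@H](CO)[C@@H]1CC[C@@H](C)C(=O)C1 | intermediate
16 | (2S,6S)-2-methyl-6-[(1R,4R)-4-methyl-3-oxocyclohexyl]heptane-1,7-diyl diacetate | CC(=O)OC[C@@H](C)CCC[C@H](COC(C)=O)[C@@H]1CC[C@@H](C)C(=O)C1 | intermediate
17 | N-({(3R,6S)-2-chloro-6-[(2S,6S)-1,7-diacetoxy-6-methylheptan-2-yl]-3-methylcyclohex-1-en-1-yl}methylidene)-N-methylmethanaminium dichlorophosphate (not isolated) | CC(=O)OC[C@@H](C)CCC[C@H](COC(C)=O)[C@@H]1CC[C@@H](C)C(Cl)=C1C=[N+](C)C.[O-]P(=O)(Cl)Cl | intermediate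
18 | (2S,6S)-6-[(1S,4R)-3-chloro-2-formyl-4-methylcyclohex-2-en-1-yl]-2-methylheptane-1,7-diyl diacetate | CC(=O)OC[C@@H](C)CCC[C@H](COC(C)=O)[C@@H]1CC[C@@H](C)C(Cl)=C1C=O | intermediate
19 | ethyl 4-(benzyloxy)-3-oxobutanoate | CCOC(=O)CC(=O)COCc1ccccc1 | starting material
20 | benzyl 4-(benzyloxy)-3-oxobutanoate | O=C(CC(=O)COCc1ccccc1)OCc1ccccc1 | intermediate
21 | benzyl (E)-4-(benzyloxy)-2-({(3R,6S)-2-chloro-6-[(2S,6S)-1,7-diacetoxy-6-methylheptan-2-yl]-3-methylcyclohex-1-en-1-yl}methylidene)-3-oxobutanoate (reactive isomer, ketone arm cis to C8a; not isolated) | CC(=O)OC[C@@H](C)CCC[C@H](COC(C)=O)[C@@H]1CC[C@@H](C)C(Cl)=C1/C=C(C(=O)OCc2ccccc2)\C(=O)COCc3ccccc3 | intermediate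
22 | benzyl (5R,8S)-4-(benzyloxy)-4a-chloro-8-[(2S,6S)-1,7-diacetoxy-6-methylheptan-2-yl]-3-hydroxy-5-methyl-4,4a,5,6,7,8-hexahydronaphthalene-2-carboxylate (positions 4 and 4a transient and unassigned; not isolated) | CC(=O)OC[C@@H](C)CCC[C@H](COC(C)=O)[C@@H]1CC[C@@H](C)C2(Cl)C1=CC(C(=O)OCc3ccccc3)=C(O)C2OCc4ccccc4 | intermediate
23 | benzyl (5R,8S)-4-(benzyloxy)-8-[(2S,6S)-1,7-diacetoxy-6-methylheptan-2-yl]-3-hydroxy-5-methyl-5,6,7,8-tetrahydronaphthalene-2-carboxylate | CC(=O)OC[C@@H](C)CCC[C@H](COC(C)=O)[C@@H]1CC[C@@H](C)c2c1cc(C(=O)OCc3ccccc3)c(O)c2OCc4ccccc4 | intermediate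
24 | (5R,8S)-8-[(2S,6S)-1,7-diacetoxy-6-methylheptan-2-yl]-3,4-dihydroxy-5-methyl-5,6,7,8-tetrahydronaphthalene-2-carboxylic acid | CC(=O)OC[C@@H](C)CCC[C@H](COC(C)=O)[C@@H]1CC[C@@H](C)c2c1cc(C(=O)O)c(O)c2O | target

## Step count and risks

Total step count: 14.
Longest linear sequence: 10 steps (1, 2, 3, 7, 8, 9, 10, 11, 13, 14). The branch from 6 through steps 4, 5 and 6 is equally long.

**Risk 1, step 13.**
- Condensation at the hindered formyl group, flanked by C1 and the chloroalkene, may stall.
- Closure may run through the C6 ketone oxygen instead of C5 (oxa-6π closure and chloride loss toward a pyrylium salt).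
- The amine base may erode C4 by deprotonating the extended acceptor.

The fallback sets out from 18 and 20 and returns at 23. It replaces the base-driven cascade by a neutral pericyclic closure of an isolated, oxygen-blocked triene.
- The TiCl4/pyridine reaction is stopped after the condensation and 21 is isolated.
- TBSOTf and Et3N in CH2Cl2 at −78 °C convert it into the (Z)-silyl trienol ether of 21 F1, in which the ketone oxygen can no longer cyclise and hydrogen is the inward substituent on C5.
- Heating in toluene at 110 °C with 2,6-lutidine should bring about thermal 6π closure and loss of HCl to the C6 silyl ether of 23 F2.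
- HF·pyridine in THF then frees the phenol to give 23.

**Risk 2, step 11.**
- In the acidic medium the ketone enolises more readily toward C4 than toward C8a, so C4 may lose its configuration before C8a is formylated.
- Attack next to the branched C1 substituent may be slow enough for unproductive chlorination of the ketone to compete.

The fallback sets out from 16 and returns at 18. It splits the transformation into three cold, separately controlled stages.
- Ti-Claisen formylation (TiCl4, Et3N, HCO2Me, CH2Cl2, −78 to 0 °C), which tolerates esters, should give the (Z)-hydroxymethylene ketone F3.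
- Me2NH in THF at rt converts it into the (E)-enaminone F4.
- POCl3 in CH2Cl2 at 0 °C turns F4 into 17, which aq NaOAc hydrolyses to 18.
- C4–H is not acidic in the vinylogous acid or amide, and no stage is run under equilibrating conditions.

**Risk 3, step 8.**
- Facial discrimination at C11 may be poor, because the catalyst has to tell a ring CH from a long CH2 chain.
- The resident C1 centre may oppose the ligand (mismatch).

The fallback sets out from 12 and returns at 16. It gives up catalyst control in favour of an enzymatic separation of epimers.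
- 9-BBN in THF followed by H2O2/NaOH gives 14 together with the C11 epimer of 14 F5.
- Burkholderia cepacia lipase and vinyl acetate in MTBE should, by the empirical size rule for β-branched primary alcohols, acylate the 11S alcohol faster. This gives the C18 acetate of 14 F6, which is separated from unreacted F5 by chromatography.
- 2 M HCl in THF removes the ketal and the silyl ether to give the keto alcohol monoacetate F7.
- Ac2O/pyridine delivers 16.

## Further compounds

F1 | step 13 | (Z)-tert-butyldimethylsilyl trienol ether of 21 (C5=C6 enol ether, C6–OTBS) | CC(=O)OC[C@@H](C)CCC[C@H](COC(C)=O)[C@@H]1CC[C@@H](C)C(Cl)=C1/C=C(C(=O)OCc2ccccc2)\C(O[Si](C)(C)C(C)(C)C)=C\OCc3ccccc3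
F2 | step 13 | C6 tert-butyldimethylsilyl ether of 23 | CC(=O)OC[C@@H](C)CCC[C@H](COC(C)=O)[C@@H]1CC[C@@H](C)c2c1cc(C(=O)OCc3ccccc3)c(O[Si](C)(C)C(C)(C)C)c2OCc4ccccc4
F3 | step 11 | (Z)-hydroxymethylene ketone of 16 (C8a=C8H–OH) | CC(=O)OC[C@@H](C)CCC[C@H](COC(C)=O)[C@@H]1CC[C@@H](C)C(=O)/C1=C\O
F4 | step 11 | (E)-dimethylaminomethylene ketone of 16 (enaminone) | CC(=O)OC[C@@H](C)CCC[C@H](COC(C)=O)[C@@H]1CC[C@@H](C)C(=O)/C1=C/N(C)C
F5 | step 8 | C11 epimer of 14 (11R) | CC(C)(C)[Si](C)(C)OC[C@@H](C)CCC[C@@H](CO)[C@@H]1CC[C@@H](C)C2(C1)OCCO2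
F6 | step 8 | C18 acetate of 14 | CC(C)(C)[Si](C)(C)OC[C@@H](C)CCC[C@H](COC(C)=O)[C@@H]1CC[C@@H](C)C2(C1)OCCO2
F7 | step 8 | (2S,6S)-7-hydroxy-6-methyl-2-[(1R,4R)-4-methyl-3-oxocyclohexyl]heptyl acetate | OC[C@@H](C)CCC[C@H](COC(C)=O)[C@@H]1CC[C@@H](C)C(=O)C1
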